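The numbers in the tables are calculated on assumed constants; the scatter is artificial.

In Friday's run, left-handed substrate falls faster than right-handed substrate: at 5.00 d, that run holds 5.0% against 21.2%.

the same everywhere: left-handed substrate 0.50 M; right-handed substrate 0.50 M
- Friday's: reagent 2.2 equiv; racemization catalyst 0.09 mol%; run made earlier
- Thursday's: reagent 2.2 equiv; racemization catalyst 0.36 mol%; run made earlier
- Saturday's: reagent 1.1 equiv; racemization catalyst 0.18 mol%; run made earlier
- flask: reagent 2.20 equiv; racemization catalyst 0.18 mol%; time 10 d

| run | time / d | left-handed substrate / % | right-handed substrate / % | left-handed product / % |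
|---|---|---|---|---|
| Friday's | 0.417 | 32.9 | 44.5 | 18.5 |
| Friday's | 1.25 | 17.4 | 38.3 | 34.5 |
| Friday's | 2.50 | 9.5 | 31.2 | 45.4 |
| Friday's | 3.00 | 8.2 | 28.1 | 46.3 |
| Friday's | 5.00 | 5.0 | 21.2 | 52.7 |
| Friday's | 6.00 | 4.3 | 18.1 | 54.2 |
| Friday's | 8.00 | 4.0 | 15.4 | 57.1 |
| Thursday's | 0.625 | 28.5 | 40.7 | 24.2 |
| Thursday's | 1.04 | 21.5 | 36.9 | 32.0 |
| Thursday's | 1.67 | 16.7 | 30.3 | 40.9 |
| Thursday's | 2.50 | 13.4 | 24.7 | 47.2 |
| Thursday's | 3.00 | 12.1 | 21.6 | 50.3 |
| Thursday's | 5.00 | 8.1 | 14.1 | 58.3 |
| Thursday's | 8.00 | 5.9 | 8.4 | 65.3 |
| Saturday's | 0.625 | 37.3 | 46.2 | 13.0 |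
| Saturday's | 2.08 | 26.5 | 39.4 | 27.1 |
| Saturday's | 4.00 | 21.6 | 33.3 | 35.1 |
| Saturday's | 6.00 | 21.2 | 30.4 | 38.6 |
| Saturday's | 8.00 | 21.1 | 27.7 | 41.7 |

(scatter of a reading: 0.5 percentage points)

- reagent is single-handed; left-handed substrate and right-handed substrate are mirror images of each other, charged as a racemate, each of them at the stated concentration
- an excess is the difference of the two amounts in percent of their sum
- an excess is below zero if the other one leads
- the handed part of reagent does not stay in what it makes, so the products of the two hands are mirror images too

- part of the left-handed substrate and right-handed substrate charged together that has reacted at 10 d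
- excess of left-handed product over right-handed product in the product at 10 d
- excess of right-handed substrate over left-handed substrate among what is left of the two at 10 d

I take the reagent to drain each hand at k[reagent], with its own k, while racemization exchanges the hands with rate constant r (dynamic kinetic resolution). I call G = (k_L − k_R)[reagent]/r the gap ratio. The excess e of right-handed over left-handed substrate stops moving where

G = 4e/(1 − e·e)

so, where the excess reads nearly still, the readings give G without any constant. I take 5.00 d as such a moment in both of these runs:

Friday's run: e = 61.8%, G = 4.00, log10 G = 0.603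
Thursday's run: e = 27.0%, G = 1.17, log10 G = 0.0668

These runs carry the flask's reagent charge, and the flask's loading lies midway between theirs in logarithms. If r follows the loading and [reagent] matches, the midpoint is 2.16, my estimate of the flask's gap ratio, drain gap over racemization rate constant.

I carry it unchanged to 10 d, and that is a judgement. Friday's run reads 3.59 at 8.00 d, lower than at 5.00 d. Thursday's run reads 0.721 at 8.00 d, also lower, from a difference of 2.5 percentage points between readings with a scatter of 0.5 points. Read backwards, the rule gives me a substrate excess of 43.7%.

The forecast, noting that the flask's loading “is the geometric mean of Friday's and Thursday's loadings”, gives 87% reacted, a product excess of 47% and a substrate excess of 34%, the last lower than mine.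

The flask gives 87.1% reacted, a product excess of 44.3% and a substrate excess of 46.2%.

    reagent → decomposition product (k = 1.10 × 10⁻⁸ s⁻¹)
    reagent + left-handed substrate → left-handed product (k = 1.30 × 10⁻⁵ L mol⁻¹ s⁻¹)
    racemization catalyst ⇌ dormant form (K = 2.30, k = 1.30 × 10⁻⁶ s⁻¹)
    reagent + right-handed substrate → right-handed product (k = 2.60 × 10⁻⁶ L mol⁻¹ s⁻¹)
    left-handed substrate + racemization catalyst ⇌ right-handed substrate + racemization catalyst, rate k5*[racemization catalyst]*[left-handed substrate] forward; the back reaction follows from the equilibrium constant (k = 0.00260 L mol⁻¹ s⁻¹)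

At 10.0 d, the flask holds 20.5% of its reagent and 44.2% of its catalyst in the racemization catalyst form. The constants then give G = 2.26, beside my 2.16, and the balance gives 45.0%. The neighbouring flask with 1.30 equiv of reagent holds 4.95% of its reagent and 44.2% racemization catalyst at that time. Its G is 0.323, lower than the flask's 2.26. The balance gives 8.03% there, and that flask stands at 16.1%.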